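The key step exploits the unsubstituted C2 of the cyclopentene ring (C1, C2, C3, C3a, C7a), which shares the C3a–C7a bond with the cyclohexene ring. Taken as a ketone, C2 is the CO unit of an intramolecular Pauson–Khand reaction that links the ethyl-bearing alkyne carbon C3 to the propenyl carbon C1 while C3a–C7a closes the six-membered ring. One operation thus converts an acyclic dienyne into the bicyclic enone, forming both rings, three C–C bonds and the C1 and C7a stereocentres. The precursor is a 1,7-enyne with vicinal quaternary carbons C4 and C5 and a Z,E-diene; C4 and C5 come from a chirality-transferring Claisen rearrangement.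

Key step: step 15

Numbering: indene numbering of the target is used for all intermediates: C1 (CHMe), C2=C3 (ethyl on C3), C3a, C4 (Me, carboxyl), C5 (Et, dienyl), C6=C7 (Me on C7), C7a.
Assumption: (E)-3-iodo-2-methylacrylic acid 1 is bought (it is otherwise made in two steps from diethyl methylmalonate and iodoform); 3, 4, 15, 19, 28 and 30 are catalogue compounds.

Step 1
Reactants: 1 (E)-3-iodo-2-methylacrylic acid
Product: 2 tert-butyl (2E)-3-iodo-2-methylprop-2-enoate
Conditions: tert-butyl 2,2,2-trichloroacetimidate, BF3·OEt2 (cat.), cyclohexane/CH2Cl2, rt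
Reagents that add atoms: tert-butyl 2,2,2-trichloroacetimidate, CC(C)(C)OC(=N)C(Cl)(Cl)Cl
Why: Acid-catalysed tert-butylation of the carboxylic acid by the imidate (imidate O-alkylation) leaves the vinyl iodide and its E geometry untouched and installs the bulky ester that later resists nucleophiles.

Step 2
Reactants: 3 (S)-but-3-en-2-ol; 4 2-ethylacrylic acid (2-methylidenebutanoic acid)
Product: 5 (2S)-but-3-en-2-yl 2-methylidenebutanoate
Conditions: DCC, DMAP (cat.), CH2Cl2, 0 °C to rt
Reagents that add atoms: none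
Why: Steglich esterification acylates the hydroxyl oxygen only, so the S carbinol centre is carried over unchanged.

Step 3
Reactants: 5 (2S)-but-3-en-2-yl 2-methylidenebutanoate
Product: 6 (5S)-3-ethyl-5-methylfuran-2(5H)-one
Conditions: second-generation Grubbs catalyst (5 mol %), CH2Cl2, 40 °C
Reagents that add atoms: none
Why: Ring-closing metathesis of the acrylate of an allylic alcohol gives the butenolide with loss of ethene, and the five-membered ring enforces the cis relation between the carbinol carbon and the carbonyl carbon that becomes the Z allylic geometry.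

Step 4
Reactants: 6 (5S)-3-ethyl-5-methylfuran-2(5H)-one
Product: 7 (2Z,4S)-2-ethylpent-2-ene-1,4-diol
Conditions: i-Bu2AlH (3 equiv), CH2Cl2, −78 to 0 °C; Rochelle salt work-up
Reagents that add atoms: none
Why: 1,2-Reduction of the unsaturated lactone by the aluminium hydride, through the lactol aluminate, opens the ring to the Z ene-diol without touching the stereocentre or the alkene geometry.

Step 5
Reactants: 7 (2Z,4S)-2-ethylpent-2-ene-1,4-diol
Product: 8 (2S,3Z)-4-[(tert-butyldimethylsilyloxy)methyl]hex-3-en-2-ol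
Conditions: TBSCl (1.05 equiv), imidazole, CH2Cl2, −20 °C
Reagents that add atoms: tert-butyldimethylsilyl chloride, CC(C)(C)[Si](C)(C)Cl
Why: Silylation under kinetic control selects the unhindered primary hydroxyl over the secondary allylic one.

Step 6
Reactants: 8 (2S,3Z)-4-[(tert-butyldimethylsilyloxy)methyl]hex-3-en-2-ol; 2 tert-butyl (2E)-3-iodo-2-methylprop-2-enoate
Product: 9 tert-butyl (2E)-3-{[(2S,3Z)-4-[(tert-butyldimethylsilyloxy)methyl]hex-3-en-2-yl]oxy}-2-methylprop-2-enoate
Conditions: CuI (10 mol %), 3,4,7,8-tetramethyl-1,10-phenanthroline (20 mol %), Cs2CO3, toluene, 80 °C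
Reagents that add atoms: none
Why: Copper-catalysed C–O cross-coupling of a vinyl iodide with an alcohol (Ullmann-type vinylation) forms the enol ether with retention of the E alkene geometry, and the carbinol centre is not involved.

Step 7
Reactants: 9 tert-butyl (2E)-3-{[(2S,3Z)-4-[(tert-butyldimethylsilyloxy)methyl]hex-3-en-2-yl]oxy}-2-methylprop-2-enoate
Product: 10 tert-butyl (2S,3S,4E)-3-[(tert-butyldimethylsilyloxy)methyl]-3-ethyl-2-formyl-2-methylhex-4-enoate
Conditions: xylene, 170 °C, sealed tube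
Reagents that add atoms: none
Why: Thermal Claisen rearrangement ([3,3]-sigmatropic shift) through a chair with the carbinol methyl equatorial: the E enol ether places the C4 methyl axial and the ester equatorial, the Z allyl terminus places CH2OSi axial and ethyl equatorial, so the S carbinol centre is relayed suprafacially into the 2S,3S pair of quaternary carbons (C4, C5) and an E propenyl group.

Step 8
Reactants: 10 tert-butyl (2S,3S,4E)-3-[(tert-butyldimethylsilyloxy)methyl]-3-ethyl-2-formyl-2-methylhex-4-enoate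
Product: 11 tert-butyl (2R,3S,4E)-3-[(tert-butyldimethylsilyloxy)methyl]-2-(2,2-dibromoethenyl)-3-ethyl-2-methylhex-4-enoate
Conditions: CBr4, PPh3, CH2Cl2, 0 °C
Reagents that add atoms: carbon tetrabromide, BrC(Br)(Br)Br
Why: Corey–Fuchs dibromoolefination (Wittig reaction of Ph3P=CBr2 made in the flask) works on the hindered, non-enolisable aldehyde and does not affect the ester, the silyl ether or the alkene.

Step 9
Reactants: 11 tert-butyl (2R,3S,4E)-3-[(tert-butyldimethylsilyloxy)methyl]-2-(2,2-dibromoethenyl)-3-ethyl-2-methylhex-4-enoate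
Product: 13 tert-butyl (2R,3S,4E)-2-(but-1-yn-1-yl)-3-[(tert-butyldimethylsilyloxy)methyl]-3-ethyl-2-methylhex-4-enoate, via lithium acetylide 12 (not isolated)
Conditions: n-BuLi (2.1 equiv), THF, −78 °C; then EtOTf, −78 to 0 °C
Reagents that add atoms: ethyl trifluoromethanesulfonate, CCOS(=O)(=O)C(F)(F)F
Why: Second stage of the Corey–Fuchs alkyne synthesis: bromine–lithium exchange, 1,2-shift of the carbenoid (Fritsch–Buttenberg–Wiechell) and deprotonation give the lithium acetylide, which the triflate ethylates at low temperature while the shielded tert-butyl ester is left alone.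

Step 10
Reactants: 13 tert-butyl (2R,3S,4E)-2-(but-1-yn-1-yl)-3-[(tert-butyldimethylsilyloxy)methyl]-3-ethyl-2-methylhex-4-enoate
Product: 14 tert-butyl (2R,3S)-2-(but-1-yn-1-yl)-3-[(tert-butyldimethylsilyloxy)methyl]-3-formyl-2-methylpentanoate
Conditions: OsO4 (2 mol %), NaIO4, 2,6-lutidine, dioxane/H2O, rt
Reagents that add atoms: osmium tetroxide, O=[Os](=O)(=O)=O; sodium periodate, [Na+].[O-]I(=O)(=O)=O
Why: Lemieux–Johnson oxidation: OsO4 dihydroxylates the disubstituted alkene much faster than the internal alkyne and periodate cleaves the diol, releasing acetaldehyde and the C6 aldehyde without touching either quaternary centre.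

Step 11
Reactants: 14 tert-butyl (2R,3S)-2-(but-1-yn-1-yl)-3-[(tert-butyldimethylsilyloxy)methyl]-3-formyl-2-methylpentanoate; 15 methyl 2-[bis(2,2,2-trifluoroethoxy)phosphoryl]propanoate
Product: 16 6-tert-butyl 1-methyl (2Z,4S,5R)-5-(but-1-yn-1-yl)-4-[(tert-butyldimethylsilyloxy)methyl]-4-ethyl-2,5-dimethylhex-2-enedioate
Conditions: KN(SiMe3)2, 18-crown-6, THF, −78 °C
Reagents that add atoms: none
Why: Still–Gennari modification of the Horner–Wadsworth–Emmons reaction: the trifluoroethyl phosphonate with a crown-ether-separated potassium ion eliminates from the kinetic adduct, giving the Z trisubstituted enoate (C5 cis to the ester carbon, the future C7a), and the aldehyde cannot enolise.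

Step 12
Reactants: 16 6-tert-butyl 1-methyl (2Z,4S,5R)-5-(but-1-yn-1-yl)-4-[(tert-butyldimethylsilyloxy)methyl]-4-ethyl-2,5-dimethylhex-2-enedioate
Product: 17 tert-butyl (2R,3S,4Z)-2-(but-1-yn-1-yl)-3-[(tert-butyldimethylsilyloxy)methyl]-3-ethyl-6-hydroxy-2,5-dimethylhex-4-enoate
Conditions: i-Bu2AlH (2.2 equiv), CH2Cl2, −78 °C
Reagents that add atoms: none
Why: Hydride reduction of the unhindered conjugated methyl ester to the allylic alcohol at low temperature, the tert-butyl ester on the quaternary carbon being sterically shielded.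

Step 13
Reactants: 17 tert-butyl (2R,3S,4Z)-2-(but-1-yn-1-yl)-3-[(tert-butyldimethylsilyloxy)methyl]-3-ethyl-6-hydroxy-2,5-dimethylhex-4-enoate
Product: 18 tert-butyl (2R,3S,4Z)-2-(but-1-yn-1-yl)-3-[(tert-butyldimethylsilyloxy)methyl]-3-ethyl-2,5-dimethyl-6-oxohex-4-enoate
Conditions: MnO2, CH2Cl2, rt
Reagents that add atoms: none
Why: MnO2 oxidises only allylic alcohols and, being neutral, does not isomerise the Z enal, which has no enolisable position.

Step 14
Reactants: 18 tert-butyl (2R,3S,4Z)-2-(but-1-yn-1-yl)-3-[(tert-butyldimethylsilyloxy)methyl]-3-ethyl-2,5-dimethyl-6-oxohex-4-enoate; 19 5-(ethanesulfonyl)-1-phenyl-1H-tetrazole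
Product: 20 tert-butyl (2R,3S,4Z,6E)-2-(but-1-yn-1-yl)-3-[(tert-butyldimethylsilyloxy)methyl]-3-ethyl-2,5-dimethylocta-4,6-dienoate
Conditions: KN(SiMe3)2, DME, −60 °C to rt
Reagents that add atoms: none
Why: Julia–Kocienski olefination: the potassium sulfonyl carbanion adds to the enal and the adduct collapses by Smiles rearrangement and loss of SO2 to the E propenyl group, leaving the Z C6=C7 bond in place.

Step 15
Reactants: 20 tert-butyl (2R,3S,4Z,6E)-2-(but-1-yn-1-yl)-3-[(tert-butyldimethylsilyloxy)methyl]-3-ethyl-2,5-dimethylocta-4,6-dienoate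
Product: 22 tert-butyl (1S,4R,5S,7aR)-5-[(tert-butyldimethylsilyloxy)methyl]-3,5-diethyl-1,4,7-trimethyl-2-oxo-2,4,5,7a-tetrahydro-1H-indene-4-carboxylate, via hexacarbonyldicobalt alkyne complex 21 (not isolated)
Conditions: Co2(CO)8 (1.1 equiv), CH2Cl2, rt; then N-methylmorpholine N-oxide (8 equiv), 0 °C to rt
Reagents that add atoms: dicobalt octacarbonyl, O=C=[Co](=C=O)(=C=O)(=C=O)[Co](=C=O)(=C=O)(=C=O)=C=O
Why: Co2(CO)8 converts the C3≡C3a alkyne into its Co2(CO)6 complex; N-oxide-induced loss of one CO lets the terminal C7a=C1 alkene of the diene bind, insert into the Co–C3a bond (C3a–C7a), take up CO at the Co–C1 bond and reductively eliminate (C2–C3) to the cyclopentenone. The closest known reaction type is the cobalt-mediated intramolecular Pauson–Khand reaction of 1,7-enynes and of dienynes to bicyclo[4.3.0]nonenones. The cyclohexene closes by 6-exo attack of C3a on the inner diene carbon C7a, pre-folded by the Z C6=C7 bond and the two quaternary carbons (Thorpe–Ingold effect), and the cyclopentenone closes by (2+2+1) carbonylative union of C3, the CO-derived C2 and C1. C1 follows from stereospecific suprafacial addition to the E alkene (methyl trans to C7), and C7a from the alkene face presented by a chair-like tether in which the flat tert-butyl ester lies pseudoequatorial beside C3 and the small C4 methyl is the only pseudoaxial group on the cobalt-bearing face (the C5 silyloxymethyl arm is pseudoaxial on the other face), so that H7a ends up cis to the C4 methyl. The step needs site selectivity for C7a=C1 over the tether alkene and over diene–alkyne (4+2) addition, both secured by geometry (closure at C6=C7 would need a cyclobutane or an anti-Bredt bridged enone, and the (4+2) adduct would hold a bridgehead alkene); the facial preference at C7a is the one element not secured by precedent.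

Step 16
Reactants: 22 tert-butyl (1S,4R,5S,7aR)-5-[(tert-butyldimethylsilyloxy)methyl]-3,5-diethyl-1,4,7-trimethyl-2-oxo-2,4,5,7a-tetrahydro-1H-indene-4-carboxylate
Product: 24 tert-butyl (1S,3aR,4R,5S,7aR)-5-[(tert-butyldimethylsilyloxy)methyl]-3,5-diethyl-1,4,7-trimethyl-2-{[(trifluoromethyl)sulfonyl]oxy}-3a,4,5,7a-tetrahydro-1H-indene-4-carboxylate, via lithium enolate 23 (not isolated)
Conditions: Li, NH3/THF, t-BuOH (1 equiv), −78 °C; NH3 removed; then PhNTf2, THF, −78 °C to rt
Reagents that add atoms: N-phenylbis(trifluoromethanesulfonimide), O=S(=O)(N(c1ccccc1)S(=O)(=O)C(F)(F)F)C(F)(F)F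
Why: Dissolving-metal conjugate reduction of the enone: the C3a carbanion of the dianion is protonated by tert-butanol anti to H7a, giving the trans ring fusion, and the regiodefined C2–C3 lithium enolate is trapped on oxygen by the triflimide (reductive enolate triflation), C1 being untouched.

Step 17
Reactants: 24 tert-butyl (1S,3aR,4R,5S,7aR)-5-[(tert-butyldimethylsilyloxy)methyl]-3,5-diethyl-1,4,7-trimethyl-2-{[(trifluoromethyl)sulfonyl]oxy}-3a,4,5,7a-tetrahydro-1H-indene-4-carboxylate
Product: 25 tert-butyl (1R,3aR,4R,5S,7aS)-5-[(tert-butyldimethylsilyloxy)methyl]-3,5-diethyl-1,4,7-trimethyl-3a,4,5,7a-tetrahydro-1H-indene-4-carboxylate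
Conditions: Pd(OAc)2 (5 mol %), PPh3, n-Bu3N, HCO2H, DMF, 60 °C
Reagents that add atoms: none
Why: Palladium-catalysed reduction of the vinyl triflate by formate (oxidative addition to zerovalent palladium, formate exchange, loss of CO2 and C–H reductive elimination) replaces OTf by H and leaves the C2=C3 alkene in place.

Step 18
Reactants: 25 tert-butyl (1R,3aR,4R,5S,7aS)-5-[(tert-butyldimethylsilyloxy)methyl]-3,5-diethyl-1,4,7-trimethyl-3a,4,5,7a-tetrahydro-1H-indene-4-carboxylate
Product: 26 tert-butyl (1R,3aR,4R,5S,7aS)-3,5-diethyl-5-(hydroxymethyl)-1,4,7-trimethyl-3a,4,5,7a-tetrahydro-1H-indene-4-carboxylate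
Conditions: HF·pyridine, pyridine, THF, 0 °C to rt
Reagents that add atoms: none
Why: Fluoride-mediated cleavage of the silyl ether under buffered conditions, which avoid an alkoxide that could attack the neighbouring ester.

Step 19
Reactants: 26 tert-butyl (1R,3aR,4R,5S,7aS)-3,5-diethyl-5-(hydroxymethyl)-1,4,7-trimethyl-3a,4,5,7a-tetrahydro-1H-indene-4-carboxylate
Product: 27 tert-butyl (1R,3aR,4R,5S,7aS)-3,5-diethyl-5-formyl-1,4,7-trimethyl-3a,4,5,7a-tetrahydro-1H-indene-4-carboxylate
Conditions: Dess–Martin periodinane, CH2Cl2, 0 °C to rt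
Reagents that add atoms: none
Why: Dess–Martin oxidation takes the neopentyl primary alcohol to the non-enolisable aldehyde under mild, non-basic conditions.

Step 20
Reactants: 27 tert-butyl (1R,3aR,4R,5S,7aS)-3,5-diethyl-5-formyl-1,4,7-trimethyl-3a,4,5,7a-tetrahydro-1H-indene-4-carboxylate; 28 2-(triphenyl-λ5-phosphanylidene)propanal
Product: 29 tert-butyl (1R,3aR,4R,5R,7aS)-3,5-diethyl-1,4,7-trimethyl-5-[(1E)-2-methyl-3-oxoprop-1-en-1-yl]-3a,4,5,7a-tetrahydro-1H-indene-4-carboxylate
Conditions: toluene, 110 °C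
Reagents that add atoms: none
Why: Wittig reaction with a formyl-stabilised ylide, which gives the E trisubstituted enal and needs heat because the aldehyde is neopentyl.

Step 21
Reactants: 29 tert-butyl (1R,3aR,4R,5R,7aS)-3,5-diethyl-1,4,7-trimethyl-5-[(1E)-2-methyl-3-oxoprop-1-en-1-yl]-3a,4,5,7a-tetrahydro-1H-indene-4-carboxylate; 30 diethyl benzylphosphonate
Product: 31 tert-butyl (1R,3aR,4R,5S,7aS)-3,5-diethyl-1,4,7-trimethyl-5-[(1E,3E)-2-methyl-4-phenylbuta-1,3-dien-1-yl]-3a,4,5,7a-tetrahydro-1H-indene-4-carboxylate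
Conditions: NaH, THF, 0 °C to rt
Reagents that add atoms: none
Why: Horner–Wadsworth–Emmons reaction of the benzylphosphonate anion with the non-enolisable enal gives the E styryl double bond and completes the E,E-diene.

Step 22
Reactants: 31 tert-butyl (1R,3aR,4R,5S,7aS)-3,5-diethyl-1,4,7-trimethyl-5-[(1E,3E)-2-methyl-4-phenylbuta-1,3-dien-1-yl]-3a,4,5,7a-tetrahydro-1H-indene-4-carboxylate
Product: 33 (1R,3aR,4R,5S,7aS)-3,5-diethyl-1,4,7-trimethyl-5-[(1E,3E)-2-methyl-4-phenylbuta-1,3-dien-1-yl]-3a,4,5,7a-tetrahydro-1H-indene-4-carboxylic acid, via trimethylsilyl ester 32 (not isolated)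
Conditions: Me3SiOTf, 2,6-lutidine, CH2Cl2, 0 °C; then aqueous NaH2PO4
Reagents that add atoms: none
Why: Silyl-triflate-mediated cleavage of the tert-butyl ester (O-silylation, loss of the tert-butyl cation as isobutene, hydrolysis of the silyl ester) works without protic acid, so the diene and the ring alkenes are not protonated and no stereocentre is touched.

Compound list
1 | (E)-3-iodo-2-methylacrylic acid | C/C(=C\I)C(=O)O | starting material
2 | tert-butyl (2E)-3-iodo-2-methylprop-2-enoate | C/C(=C\I)C(=O)OC(C)(C)C | intermediate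
3 | (S)-but-3-en-2-ol | C[C@H](O)C=C | starting material
4 | 2-ethylacrylic acid (2-methylidenebutanoic acid) | CCC(=C)C(=O)O | starting material
5 | (2S)-but-3-en-2-yl 2-methylidenebutanoate | CCC(=C)C(=O)O[C@@H](C)C=C | intermediate
6 | (5S)-3-ethyl-5-methylfuran-2(5H)-one | CCC1=C[C@H](C)OC1=O | intermediate
7 | (2Z,4S)-2-ethylpent-2-ene-1,4-diol | C[C@H](O)/C=C(CC)\CO | intermediate
8 | (2S,3Z)-4-[(tert-butyldimethylsilyloxy)methyl]hex-3-en-2-ol | C[C@H](O)/C=C(CC)\CO[Si](C)(C)C(C)(C)C | intermediate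
9 | tert-butyl (2E)-3-{[(2S,3Z)-4-[(tert-butyldimethylsilyloxy)methyl]hex-3-en-2-yl]oxy}-2-methylprop-2-enoate | C/C(=C\O[C@@H](C)/C=C(CC)\CO[Si](C)(C)C(C)(C)C)C(=O)OC(C)(C)C | intermediate
10 | tert-butyl (2S,3S,4E)-3-[(tert-butyldimethylsilyloxy)methyl]-3-ethyl-2-formyl-2-methylhex-4-enoate | O=C[C@@](C)(C(=O)OC(C)(C)C)[C@@](CC)(CO[Si](C)(C)C(C)(C)C)/C=C/C | intermediate
11 | tert-butyl (2R,3S,4E)-3-[(tert-butyldimethylsilyloxy)methyl]-2-(2,2-dibromoethenyl)-3-ethyl-2-methylhex-4-enoate | BrC(Br)=C[C@@](C)(C(=O)OC(C)(C)C)[C@@](CC)(CO[Si](C)(C)C(C)(C)C)/C=C/C | intermediate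
12 | lithium acetylide of tert-butyl (2R,3S,4E)-3-[(tert-butyldimethylsilyloxy)methyl]-3-ethyl-2-ethynyl-2-methylhex-4-enoate | [Li]C#C[C@@](C)(C(=O)OC(C)(C)C)[C@@](CC)(CO[Si](C)(C)C(C)(C)C)/C=C/C | intermediate
13 | tert-butyl (2R,3S,4E)-2-(but-1-yn-1-yl)-3-[(tert-butyldimethylsilyloxy)methyl]-3-ethyl-2-methylhex-4-enoate | CCC#C[C@@](C)(C(=O)OC(C)(C)C)[C@@](CC)(CO[Si](C)(C)C(C)(C)C)/C=C/C | intermediate
14 | tert-butyl (2R,3S)-2-(but-1-yn-1-yl)-3-[(tert-butyldimethylsilyloxy)methyl]-3-formyl-2-methylpentanoate | CCC#C[C@@](C)(C(=O)OC(C)(C)C)[C@@](CC)(CO[Si](C)(C)C(C)(C)C)C=O | intermediate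
15 | methyl 2-[bis(2,2,2-trifluoroethoxy)phosphoryl]propanoate | COC(=O)C(C)P(=O)(OCC(F)(F)F)OCC(F)(F)F | starting material
16 | 6-tert-butyl 1-methyl (2Z,4S,5R)-5-(but-1-yn-1-yl)-4-[(tert-butyldimethylsilyloxy)methyl]-4-ethyl-2,5-dimethylhex-2-enedioate | CCC#C[C@@](C)(C(=O)OC(C)(C)C)[C@@](CC)(CO[Si](C)(C)C(C)(C)C)/C=C(C)\C(=O)OC | intermediate
17 | tert-butyl (2R,3S,4Z)-2-(but-1-yn-1-yl)-3-[(tert-butyldimethylsilyloxy)methyl]-3-ethyl-6-hydroxy-2,5-dimethylhex-4-enoate | CCC#C[C@@](C)(C(=O)OC(C)(C)C)[C@@](CC)(CO[Si](C)(C)C(C)(C)C)/C=C(C)\CO | intermediate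
18 | tert-butyl (2R,3S,4Z)-2-(but-1-yn-1-yl)-3-[(tert-butyldimethylsilyloxy)methyl]-3-ethyl-2,5-dimethyl-6-oxohex-4-enoate | CCC#C[C@@](C)(C(=O)OC(C)(C)C)[C@@](CC)(CO[Si](C)(C)C(C)(C)C)/C=C(C)\C=O | intermediate
19 | 5-(ethanesulfonyl)-1-phenyl-1H-tetrazole | CCS(=O)(=O)c1nnnn1-c1ccccc1 | starting material
20 | tert-butyl (2R,3S,4Z,6E)-2-(but-1-yn-1-yl)-3-[(tert-butyldimethylsilyloxy)methyl]-3-ethyl-2,5-dimethylocta-4,6-dienoate (the dienyne precursor of the key step) | CCC#C[C@@](C)(C(=O)OC(C)(C)C)[C@@](CC)(CO[Si](C)(C)C(C)(C)C)/C=C(C)\C=C\C | intermediate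
21 | hexacarbonyldicobalt complex of the but-1-ynyl triple bond of 20, Co2(CO)6(alkyne) | CCC12[Co]3(=C=O)(=C=O)(=C=O)[Co]1(=C=O)(=C=O)(=C=O)C23[C@@](C)(C(=O)OC(C)(C)C)[C@@](CC)(CO[Si](C)(C)C(C)(C)C)/C=C(C)\C=C\C | intermediate
22 | tert-butyl (1S,4R,5S,7aR)-5-[(tert-butyldimethylsilyloxy)methyl]-3,5-diethyl-1,4,7-trimethyl-2-oxo-2,4,5,7a-tetrahydro-1H-indene-4-carboxylate (the bicyclic enone) | CCC1=C2[C@@](C)(C(=O)OC(C)(C)C)[C@@](CC)(CO[Si](C)(C)C(C)(C)C)C=C(C)[C@H]2[C@H](C)C1=O | intermediate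
23 | lithium enolate (OLi on C2, C2=C3) of the trans-fused 3a-hydro ketone | CCC1=C(O[Li])[C@@H](C)[C@@H]2C(C)=C[C@@](CO[Si](C)(C)C(C)(C)C)(CC)[C@](C)(C(=O)OC(C)(C)C)[C@@H]12 | intermediate
24 | tert-butyl (1S,3aR,4R,5S,7aR)-5-[(tert-butyldimethylsilyloxy)methyl]-3,5-diethyl-1,4,7-trimethyl-2-{[(trifluoromethyl)sulfonyl]oxy}-3a,4,5,7a-tetrahydro-1H-indene-4-carboxylate | CCC1=C(OS(=O)(=O)C(F)(F)F)[C@@H](C)[C@@H]2C(C)=C[C@@](CO[Si](C)(C)C(C)(C)C)(CC)[C@](C)(C(=O)OC(C)(C)C)[C@@H]12 | intermediate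
25 | tert-butyl (1R,3aR,4R,5S,7aS)-5-[(tert-butyldimethylsilyloxy)methyl]-3,5-diethyl-1,4,7-trimethyl-3a,4,5,7a-tetrahydro-1H-indene-4-carboxylate | CCC1=C[C@@H](C)[C@@H]2C(C)=C[C@@](CO[Si](C)(C)C(C)(C)C)(CC)[C@](C)(C(=O)OC(C)(C)C)[C@@H]12 | intermediate
26 | tert-butyl (1R,3aR,4R,5S,7aS)-3,5-diethyl-5-(hydroxymethyl)-1,4,7-trimethyl-3a,4,5,7a-tetrahydro-1H-indene-4-carboxylate | CCC1=C[C@@H](C)[C@@H]2C(C)=C[C@@](CO)(CC)[C@](C)(C(=O)OC(C)(C)C)[C@@H]12 | intermediate
27 | tert-butyl (1R,3aR,4R,5S,7aS)-3,5-diethyl-5-formyl-1,4,7-trimethyl-3a,4,5,7a-tetrahydro-1H-indene-4-carboxylate | CCC1=C[C@@H](C)[C@@H]2C(C)=C[C@@](C=O)(CC)[C@](C)(C(=O)OC(C)(C)C)[C@@H]12 | intermediate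
28 | 2-(triphenyl-λ5-phosphanylidene)propanal | CC(C=O)=P(c1ccccc1)(c1ccccc1)c1ccccc1 | starting material
29 | tert-butyl (1R,3aR,4R,5R,7aS)-3,5-diethyl-1,4,7-trimethyl-5-[(1E)-2-methyl-3-oxoprop-1-en-1-yl]-3a,4,5,7a-tetrahydro-1H-indene-4-carboxylate | CCC1=C[C@@H](C)[C@@H]2C(C)=C[C@@](/C=C(C)/C=O)(CC)[C@](C)(C(=O)OC(C)(C)C)[C@@H]12 | intermediate
30 | diethyl benzylphosphonate | CCOP(=O)(Cc1ccccc1)OCC | starting material
31 | tert-butyl (1R,3aR,4R,5S,7aS)-3,5-diethyl-1,4,7-trimethyl-5-[(1E,3E)-2-methyl-4-phenylbuta-1,3-dien-1-yl]-3a,4,5,7a-tetrahydro-1H-indene-4-carboxylate | CCC1=C[C@@H](C)[C@@H]2C(C)=C[C@@](/C=C(C)/C=C/c3ccccc3)(CC)[C@](C)(C(=O)OC(C)(C)C)[C@@H]12 | intermediate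
32 | trimethylsilyl ester of 33 | CCC1=C[C@@H](C)[C@@H]2C(C)=C[C@@](/C=C(C)/C=C/c3ccccc3)(CC)[C@](C)(C(=O)O[Si](C)(C)C)[C@@H]12 | intermediate
33 | (1R,3aR,4R,5S,7aS)-3,5-diethyl-1,4,7-trimethyl-5-[(1E,3E)-2-methyl-4-phenylbuta-1,3-dien-1-yl]-3a,4,5,7a-tetrahydro-1H-indene-4-carboxylic acid (CNP0226943.1) | CCC1=C[C@@H](C)[C@@H]2C(C)=C[C@@](/C=C(C)/C=C/c3ccccc3)(CC)[C@](C)(C(=O)O)[C@@H]12 | target

Total step count: 22.
Longest linear sequence: 21 steps (steps 2 to 22, from 3 and 4 to 33); step 1 prepares the vinyl iodide 2 for step 6.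

Steps most likely to fail

1. Step 15 (key step). Insertion of the 1,2-disubstituted, conjugated C7a=C1 alkene into the cobalt–alkyne complex may be slower than decomplexation or binding of the diene to cobalt, so that no bicyclic ketone forms. Independently, insertion may take the wrong alkene face at C7a, which this fallback does not correct. The fallback sets out from 18 and comes back at 22, and it brings in the C1 methyl after ring closure. Methylenation of enal 18 (Ph3P=CH2 from Ph3PCH3Br and KN(SiMe3)2, THF, 0 °C) would give the vinyl-terminated dienyne F1, whose monosubstituted alkene is the most willing Pauson–Khand partner. The same Co2(CO)8/N-oxide closure would give the C1-unsubstituted enone F2. Kinetic deprotonation at C1 (LiN(i-Pr)2, THF, −78 °C) and iodomethane would then place the methyl group anti to C7, cis to H7a, which is also the more stable epimer, and give 22.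

2. Step 16. Protonation of the C3a carbanion may occur syn to H7a and give the cis ring fusion, or electron transfer to the ester may compete.

3. Step 7. The rearrangement joins two fully substituted carbons and may need a temperature at which the tert-butyl ester loses isobutene (after which the formyl acid would decarboxylate), or the boat pathway may compete and erode the diastereoselectivity. The fallback sets out from 8 and comes back at 10, and it forms the same C4–C5 bond near room temperature by an Ireland–Claisen rearrangement. Esterification of 8 with 3-tert-butoxy-2-methyl-3-oxopropanoic acid (DCC, DMAP, CH2Cl2) would give the mixed malonate F3. LiN(SiMe3)2 and Me3SiCl (THF, −78 °C to rt) would give, through the lithium-chelated enolate, the silyl ketene acetal with the allyloxy group cis to the methyl; this maps onto the same chair and, after hydrolysis of the silyl ester, gives the acid F4. The acid would be converted into the acid chloride F5 (1-chloro-N,N,2-trimethylprop-1-en-1-amine, CH2Cl2) and reduced with LiAlH(O-t-Bu)3 (THF, −78 °C) to aldehyde 10.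

Further compounds
F1 | step 15 | tert-butyl (2R,3S,4Z)-2-(but-1-yn-1-yl)-3-[(tert-butyldimethylsilyloxy)methyl]-3-ethyl-2,5-dimethylhepta-4,6-dienoate | CCC#C[C@@](C)(C(=O)OC(C)(C)C)[C@@](CC)(CO[Si](C)(C)C(C)(C)C)/C=C(C)\C=C
F2 | step 15 | tert-butyl (4R,5S,7aR)-5-[(tert-butyldimethylsilyloxy)methyl]-3,5-diethyl-4,7-dimethyl-2-oxo-2,4,5,7a-tetrahydro-1H-indene-4-carboxylate | CCC1=C2[C@@](C)(C(=O)OC(C)(C)C)[C@@](CC)(CO[Si](C)(C)C(C)(C)C)C=C(C)[C@H]2CC1=O
F3 | step 7 | 1-tert-butyl 3-[(2S,3Z)-4-[(tert-butyldimethylsilyloxy)methyl]hex-3-en-2-yl] 2-methylpropanedioate | CC(C(=O)OC(C)(C)C)C(=O)O[C@@H](C)/C=C(CC)\CO[Si](C)(C)C(C)(C)C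
F4 | step 7 | (2S,3S,4E)-2-(tert-butoxycarbonyl)-3-[(tert-butyldimethylsilyloxy)methyl]-3-ethyl-2-methylhex-4-enoic acid | OC(=O)[C@@](C)(C(=O)OC(C)(C)C)[C@@](CC)(CO[Si](C)(C)C(C)(C)C)/C=C/C
F5 | step 7 | acid chloride of F4 | O=C(Cl)[C@@](C)(C(=O)OC(C)(C)C)[C@@](CC)(CO[Si](C)(C)C(C)(C)C)/C=C/C
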